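The numbers in the tables come from a simulation on assumed constants, noise included.

At early times the readings say little: at 25.0 s the dawn run, which is the asked flask followed so far, reads 1.2% and the dusk run 0%. None of X starts in solution, so I read this as an induction period while G builds up.

all flasks: Q 0.80 M

| charge | X | remark | time |
|---|---|---|---|
| dawn | 1.05 equiv | the very flask that is asked about, followed so far |  |
| dusk | 0.70 equiv | run made earlier |  |
| flask | 1.05 equiv |  | 2.5 min |

- dawn (time / s: D / %): 10.0: 0.6; 15.0: 0.2; 25.0: 1.2; 50.0: 4.1
- dusk (time / s: D / %): 10.0: 0; 15.0: 0.3; 25.0: 0; 40.0: 1.9; 60.0: 3.7; 120: 9.4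

(readings scatter by 0.5 percentage points)

1. D at 2.5 min, in percent of the Q charged
2. concentration of G in solution at 2.5 min, in percent of saturation

- as a solid, counted per litre of solution: X
- at the start none of X is in solution
- G is what X becomes in solution

The dawn run stops at 50.0 s, so I borrow from the dusk run. The rise of D between its last two readings, per unit time, is 0.0570 min⁻¹ as a fraction of the Q charged, and this is what I carry: the steady rate of D as read off the dusk run, with the scatter of those two readings. Integrating this constant rate on from the last dusk reading gives 12.2% at 2.5 min. This is a risk, because it assumes the charge of X does not matter, while the dawn reading at 50.0 s stands 1.3 percentage points above the line, against a scatter of 0.5 points. G was never read, so I reckon no saturation.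

The forecast gives 15% of D, more than my figure, and 82% of saturation, holding that “G is levelling off towards saturation”.

The flask gives 11.9% and 31.4%. The forecast's D is within tolerance and its saturation is 51 points too high, while my line lies 0.30 points above the flask's D.

    X ⇌ G, rate k1*(cs1 - [G]) while solid is left; crystals form when [G] > cs1 (solubility = 0.310 M, k = 0.00730 s⁻¹)
    Q + G ⇌ Z (K = 58.0 M⁻¹, k = 0.0110 M⁻¹ s⁻¹)
    Q + G ⇌ D (K = 2.80 M⁻¹, k = 0.0210 M⁻¹ s⁻¹)

At 2.50 min this flask makes G 1.25 times faster than it uses it up, each step taken net. There c(G) stands at 0.0975 M, up from 0.0713 M at 1.25 min. For the same flask read at 1.5 min, the steady rate taken back from the last dusk reading gives 6.55%, and the simulation gives 6.97%.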